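Count what the readings lack: subtract substrate and target from the charge, and call the rest the pool.

all flasks: substrate 10 mM
- violet: partner 40 mM; run made earlier
- ochre: partner 56 mM; run made earlier
- red: partner 88 mM; run made earlier
- south-east: partner 40.0 mM (fed, over 8.00 d); all but partner at the start; partner goes in evenly over 8.00 d, the run ends at 10 d; time 10 d
- north-west: partner 40.0 mM; everything together in a closed stirred flask, run for 10 d; time 10 d
- south-west: partner 40.0 mM; a single well-mixed tank run continuously and read at steady state, 10 d in it on average
- south: partner 40.0 mM; one stirred flow tank at steady state, fed with the mixture as stated, mean residence time 50.0 d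

| run | time / d | target / % | substrate / % |
|---|---|---|---|
| violet | 0.833 | 4.5 | 61.2 |
| violet | 1.67 | 7.7 | 37.1 |
| violet | 4.00 | 15.7 | 8.9 |
| violet | 10.0 | 29.6 | 1.6 |
| ochre | 0.500 | 0.9 | 75.4 |
| ochre | 1.04 | 5.1 | 52.8 |
| ochre | 2.50 | 12.2 | 24.5 |
| ochre | 6.00 | 23.1 | 2.5 |
| red | 0.833 | 4.6 | 62.6 |
| red | 2.00 | 10.6 | 30.2 |
| red | 4.00 | 16.6 | 10.9 |
| red | 6.00 | 26.7 | 2.7 |

(standard deviation of a reading: 1 percentage point)

1. order of the set-ups by the amount of target at the outlet or at the end, in percent of the substrate put in, highest first (south-east / north-west / south-west / south)
2. amount of target at the outlet or at the end, in percent of the substrate put in, south-east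
3. amount of target at the outlet or at the end, in percent of the substrate put in, north-west
4. amount of target at the outlet or at the end, in percent of the substrate put in, south-west
5. amount of target at the outlet or at the end, in percent of the substrate put in, south

- the stated concentrations are those of everything mixed, before any reaction; amounts are the same in each set-up
- the feed brings no volume worth counting
- the earlier runs were made in a closed, stirred flask

In the violet run, between 4.00 d and 10.0 d, I read 0.0321 d⁻¹ for the pool constant, the target made per day divided by the pool. Over the first 0.833 d the same run read 0.315 d⁻¹, ten times the late value.

I took this as a pseudo-first-order constant that follows c_partner as it stands at the moment. If one partner goes per substrate, the 10 mM of substrate could take a quarter of the 40 mM of partner, so I concluded that something unread was also removing partner. At 4.00 d red, with 88 mM, read 16.6% of target against 15.7% in violet, which as a reading gives an order in the charge of 0.0707.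

Then I bracketed the south tank. Its balance makes target over pool equal the constant times 50.0 d, and substrate, with 0.605 d⁻¹ read from violet, leaves 3.20%. The early constant gave an upper bound of 91.0%, provided c_partner in the tank stood no higher than in violet's first window. The late constant gave a lower bound of 59.7%, provided c_partner in the tank stood no lower than in violet's late window. I committed to the lower edge, expecting the unread loss to work in the tank too. North-west repeats violet, so I took 29.6%.

The forecast gave the order south > north-west > south-east > south-west, with 28.5%, 29.8%, 25% and 42% for south-east, north-west, south-west and south, the last lower than my lower bound, in its words “I guess about 42%, with wide uncertainty”.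

The order came out south > south-east > south-west > north-west, with 42.4%, 29.6%, 33.8% and 60.7% for south-east, north-west, south-west and south, so south stood higher than my lower bound and lower than my upper one.

    2 partner → self-condensation product (k = 0.0101 L mol⁻¹ min⁻¹)
    substrate → intermediate A (k = 4.09 × 10⁻⁴ min⁻¹)
    partner + intermediate A ⇌ intermediate B (K = 28.2 L mol⁻¹, k = 0.0113 L mol⁻¹ min⁻¹)
    partner + intermediate A → target (k = 0.00588 L mol⁻¹ min⁻¹)

At the south outlet, intermediate A held 32.1% of the substrate charged. In the south-west tank, with 14.5% of substrate left, the pool constant came to 0.0654 d⁻¹, twice violet's late value, where c_partner stood at 9.49 mM.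

The data were computed with constants of no real substance; noise was put on by code.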